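**Plan**

- Retrosynthesis: first the three O–methyl bonds and the saturation of C5–C8 are taken back, then the C6–C7 bond of the macrocycle is cut, then the two aryl–CH2 bonds (ring A–C1 and ring B–C12), and last the diaryl ether C–O bond. The chain is numbered C1 (on ring A, the ring with one OH) to C12 (on ring B, the ring whose two OH groups flank the ether oxygen).
- Enabling feature: the bridge between ring A and ring B has twelve carbons and C6–C7 is its exact midpoint, so each ring carries the same six-carbon hex-5-ynyl arm and the terminal alkyne carbons C6 and C7 are joined to each other by homocoupling.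
- Forward order: a Chan–Lam coupling joins ring A to ring B, one double Negishi coupling attaches both arms, desilylation frees the alkynes, an Eglinton coupling closes the only new ring (the 20-membered macrocycle), and hydrogenation plus BBr3 demethylation finish the target.
- Stereochemistry: the target has no stereocentre and no stereogenic double bond, and the diyne is reduced fully to methylenes, so nothing has to be set.

Key step: step 6

Remark on the chemistry: the target SMILES carries no stereodescriptors and the structure is achiral, so it is treated as one achiral compound. The phenols are kept as methyl ethers until the last step because free phenols, above all the 1,2,3-trioxygenated ring B, would be oxidised by Cu(OAc)2 during the ring closure.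

**Route**

Step 1
Reactants: 1 6-chlorohex-1-yne
Product: 3 6-chloro-1-(trimethylsilyl)hex-1-yne, via lithium acetylide 2 (not isolated)
Conditions: n-BuLi (1.05 equiv), THF, −78 °C; then TMSCl, −78 °C → rt
Reagents that add atoms: chlorotrimethylsilane (TMSCl), C[Si](C)(C)Cl
Why: Deprotonation of the terminal alkyne by n-BuLi at −78 °C is far faster than any attack on the primary chloride, and C-silylation of the lithium acetylide (acetylide silylation) masks the acidic C–H that would otherwise quench the organozinc reagent of step 4.

Step 2
Reactants: 3 6-chloro-1-(trimethylsilyl)hex-1-yne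
Product: 4 6-iodo-1-(trimethylsilyl)hex-1-yne
Conditions: NaI (3 equiv), acetone, reflux
Reagents that add atoms: sodium iodide, [Na+].[I-]
Why: Finkelstein halide exchange, an SN2 displacement of the primary chloride by iodide driven by precipitation of NaCl from acetone, should give the iodide needed for mild zinc insertion without touching the silylalkyne.

Step 3
Reactants: 5 4-bromo-2,6-dimethoxyphenol; 6 (3-bromo-5-methoxyphenyl)boronic acid (2 equiv)
Product: 7 5-bromo-2-(3-bromo-5-methoxyphenoxy)-1,3-dimethoxybenzene
Conditions: Cu(OAc)2 (2 equiv), pyridine (5 equiv), 4 Å MS, CH2Cl2, dry air, rt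
Reagents that add atoms: none
Why: Chan–Lam O-arylation, in which the aryl group is transferred from boron to a copper phenoxide and C–O reductive elimination follows from a trivalent copper intermediate, runs at room temperature where neither C–Br bond reacts, and phenols with two ortho substituents are established partners.

Step 4
Reactants: 4 6-iodo-1-(trimethylsilyl)hex-1-yne (2.6 equiv); 7 5-bromo-2-(3-bromo-5-methoxyphenoxy)-1,3-dimethoxybenzene
Product: 9 1,3-dimethoxy-2-{3-methoxy-5-[6-(trimethylsilyl)hex-5-yn-1-yl]phenoxy}-5-[6-(trimethylsilyl)hex-5-yn-1-yl]benzene, via alkylzinc iodide 8 (not isolated)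
Conditions: 4, activated Zn dust, LiCl, THF, 40 °C; then 7, Pd(OAc)2 (4 mol %), SPhos (8 mol %), THF, rt → 50 °C
Reagents that add atoms: none
Why: LiCl-promoted zinc insertion into the primary iodide followed by double Negishi coupling should work because the alkylzinc iodide tolerates the silylalkyne and the zerovalent palladium catalyst formed from Pd(OAc)2 and SPhos inserts into both electron-rich C–Br bonds and forms the primary alkyl–aryl bond faster than β-hydride elimination, so ring A and ring B receive the same arm in one operation.

Step 5
Reactants: 9 the bis(trimethylsilylalkyne) from step 4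
Product: 10 5-(hex-5-yn-1-yl)-2-[3-(hex-5-yn-1-yl)-5-methoxyphenoxy]-1,3-dimethoxybenzene
Conditions: K2CO3 (0.3 equiv), MeOH/THF (2:1), rt
Reagents that add atoms: none
Why: Protodesilylation of a trimethylsilylalkyne by catalytic methoxide cleaves only the C(sp)–Si bonds and leaves the aryl ethers untouched.

Step 6
Reactants: 10 5-(hex-5-yn-1-yl)-2-[3-(hex-5-yn-1-yl)-5-methoxyphenoxy]-1,3-dimethoxybenzene
Product: 11 macrocyclic 1,3-diyne trimethyl ether (20-membered ring; C1–C4 and C9–C12 methylene, C5≡C6–C7≡C8)
Conditions: Cu(OAc)2 (10 equiv), pyridine, 60 °C; 10 added by syringe pump over 12 h, final concentration ca. 1 mM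
Reagents that add atoms: none
Why: Each terminal alkyne is deprotonated in pyridine while bound to copper to give a copper acetylide, and two acetylide ligands on divalent copper acetate centres couple at carbon, reducing two Cu(OAc)2 to CuOAc and forming the C6–C7 bond of the 1,3-diyne. The closest known reaction type is the Glaser–Eglinton oxidative homocoupling used to cyclise α,ω-diynes to macrocyclic 1,3-diynes and cyclophanes. The one ring closed is the 20-membered macrocycle, formed by end-to-end C(sp)–C(sp) coupling of the two alkyne termini, with the linear C5–C8 rod accommodated by four flexible methylenes on each side and the bent diaryl ether hinge. No stereocentre is created. The selectivity needed is ring closure over intermolecular oligomerisation, which slow addition into excess Cu(OAc)2 at high dilution should provide; the substrate helps because both termini are identical, so no cross-selectivity arises, and because all three phenols are methyl ethers, so nothing else is oxidised by divalent copper.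

Step 7
Reactants: 11 macrocyclic 1,3-diyne trimethyl ether
Product: 12 saturated macrocycle trimethyl ether (tri-O-methyl ether of the target)
Conditions: H2 (1 atm), 10% Pd/C, EtOAc, rt
Reagents that add atoms: none
Why: Catalytic hydrogenation over Pd/C adds four equivalents of H2 to the conjugated diyne to give the C5–C8 tetramethylene segment, while the aryl methyl ethers and the diaryl ether are inert under these conditions.

Step 8
Reactants: 12 saturated macrocycle trimethyl ether
Product: 14 target CNP0314249.0 (macrocyclic triol), via tris(dibromoboryl) ether 13 (not isolated)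
Conditions: BBr3 (6 equiv), CH2Cl2, −78 °C → rt; then H2O, 0 °C, work-up under argon
Reagents that add atoms: none
Why: BBr3 demethylation of aryl methyl ethers proceeds by boron coordination at each methoxy oxygen and bromide attack at methyl, the diaryl ether has no carbon open to SN2 attack and should survive, and hydrolysis of the aryl borates on work-up frees the three phenols.

**Compound list**

1 | 6-chlorohex-1-yne | C#CCCCCCl | starting material
2 | (6-chlorohex-1-yn-1-yl)lithium | [Li]C#CCCCCCl | intermediate
3 | 6-chloro-1-(trimethylsilyl)hex-1-yne | C[Si](C)(C)C#CCCCCCl | intermediate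
4 | 6-iodo-1-(trimethylsilyl)hex-1-yne | C[Si](C)(C)C#CCCCCI | intermediate
5 | 4-bromo-2,6-dimethoxyphenol | COc1cc(Br)cc(OC)c1O | starting material
6 | (3-bromo-5-methoxyphenyl)boronic acid | COc1cc(Br)cc(c1)B(O)O | starting material
7 | 5-bromo-2-(3-bromo-5-methoxyphenoxy)-1,3-dimethoxybenzene | COc1cc(Br)cc(c1)Oc1c(OC)cc(Br)cc1OC | intermediate
8 | [6-(trimethylsilyl)hex-5-yn-1-yl]zinc iodide (LiCl-solubilised, formed in the flask) | C[Si](C)(C)C#CCCCC[Zn]I | intermediate
9 | 1,3-dimethoxy-2-{3-methoxy-5-[6-(trimethylsilyl)hex-5-yn-1-yl]phenoxy}-5-[6-(trimethylsilyl)hex-5-yn-1-yl]benzene | COc1cc(CCCCC#C[Si](C)(C)C)cc(c1)Oc1c(OC)cc(CCCCC#C[Si](C)(C)C)cc1OC | intermediate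
10 | 5-(hex-5-yn-1-yl)-2-[3-(hex-5-yn-1-yl)-5-methoxyphenoxy]-1,3-dimethoxybenzene | COc1cc(CCCCC#C)cc(c1)Oc1c(OC)cc(CCCCC#C)cc1OC | intermediate
11 | macrocyclic 1,3-diyne trimethyl ether (20-membered diaryl ether cyclophane, C5≡C6–C7≡C8) | COc1cc2cc(c1)Oc1c(OC)cc(cc1OC)CCCCC#CC#CCCCC2 | intermediate
12 | saturated macrocycle trimethyl ether (dodecamethylene bridge) | COc1cc2cc(c1)Oc1c(OC)cc(cc1OC)CCCCCCCCCCCC2 | intermediate
13 | tris(dibromoboryl) ether of the target (formed in the flask) | BrB(Br)Oc1cc2cc(c1)Oc1c(OB(Br)Br)cc(cc1OB(Br)Br)CCCCCCCCCCCC2 | intermediate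
14 | CNP0314249.0: 20-membered diaryl ether cyclophane with a dodecamethylene bridge, one OH on ring A and two OH on ring B flanking the ether oxygen | Oc1cc2cc(c1)Oc1c(O)cc(cc1O)CCCCCCCCCCCC2 | target

**Step count**

Total: 8 steps. Longest linear sequence: 7 steps (steps 1, 2, 4, 5, 6, 7, 8, from 6-chlorohex-1-yne); the diaryl ether branch (step 3) joins at step 4.

**Steps most likely to fail, with fallbacks**

Step 6. Intermolecular coupling to open-chain and cyclic oligomers may outrun ring closure, or closure may be slow because the rigid diyne rod has to span the para-linked ring B. The fallback forms the same C6–C7 bond at the alkene oxidation level by ring-closing metathesis. It sets out from dibromide 7. Double Negishi coupling (Pd(OAc)2, SPhos, THF) with hept-6-enylzinc bromide F1, made from 7-bromohept-1-ene with activated Zn dust and LiCl, should give 5-(hept-6-enyl)-2-[3-(hept-6-enyl)-5-methoxyphenoxy]-1,3-dimethoxybenzene F2. Ring-closing metathesis with second-generation Grubbs catalyst in CH2Cl2 at reflux and about 1 mM should give the macrocyclic C6=C7 alkene F3 as an E/Z mixture of no consequence. Hydrogenation over Pd/C then returns to the route at compound 12.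

Step 4. The second coupling may stall at the mono-alkylated bromide, the arm may be lost by protodezincation, or the 6-silylhex-5-ynyl chain may cyclise by a radical pathway during zinc insertion. The fallback builds the arms stepwise and sets out from dibromide 7. Double Sonogashira coupling with pent-4-yn-1-ol (PdCl2(PPh3)2, CuI, Et3N, 70 °C) should give 5-{3-[4-(5-hydroxypent-1-ynyl)-2,6-dimethoxyphenoxy]-5-methoxyphenyl}pent-4-yn-1-ol F4. Hydrogenation over Pd/C should give 5-{3-[4-(5-hydroxypentyl)-2,6-dimethoxyphenoxy]-5-methoxyphenyl}pentan-1-ol F5. Dess–Martin oxidation should give 5-{3-[2,6-dimethoxy-4-(5-oxopentyl)phenoxy]-5-methoxyphenyl}pentanal F6. Ohira–Bestmann homologation (dimethyl (1-diazo-2-oxopropyl)phosphonate, K2CO3, MeOH) converts both aldehydes to terminal alkynes and returns to the route at compound 10, bypassing step 5.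

Step 3. O-arylation of the phenol with two ortho substituents may be slow, so that oxidative degradation of the electron-rich phenol and protodeboronation or homocoupling of the boronic acid consume the partners. The fallback is a metal-free arylation with a diaryliodonium salt and sets out from phenol 5. 1-Bromo-3-iodo-5-methoxybenzene is oxidised with mCPBA and TsOH·H2O in MeCN and treated with 1,3,5-trimethoxybenzene to give (3-bromo-5-methoxyphenyl)(2,4,6-trimethoxyphenyl)iodonium 4-methylbenzenesulfonate F7. The phenoxide of 5 (t-BuOK, THF, rt → 40 °C) should take up the less electron-rich aryl group, the trimethoxyphenyl group acting as the non-transferred ligand, and the C–Br bonds are not touched. This returns to the route at compound 7.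

**Further compounds**

F1 | step 6 | hept-6-enylzinc bromide | C=CCCCCC[Zn]Br
F2 | step 6 | 5-(hept-6-enyl)-2-[3-(hept-6-enyl)-5-methoxyphenoxy]-1,3-dimethoxybenzene | COc1cc(CCCCCC=C)cc(c1)Oc1c(OC)cc(CCCCCC=C)cc1OC
F3 | step 6 | macrocyclic C6=C7 alkene trimethyl ether (E/Z mixture) | COc1cc2cc(c1)Oc1c(OC)cc(cc1OC)CCCCCC=CCCCCC2
F4 | step 4 | 5-{3-[4-(5-hydroxypent-1-ynyl)-2,6-dimethoxyphenoxy]-5-methoxyphenyl}pent-4-yn-1-ol | COc1cc(C#CCCCO)cc(c1)Oc1c(OC)cc(C#CCCCO)cc1OC
F5 | step 4 | 5-{3-[4-(5-hydroxypentyl)-2,6-dimethoxyphenoxy]-5-methoxyphenyl}pentan-1-ol | COc1cc(CCCCCO)cc(c1)Oc1c(OC)cc(CCCCCO)cc1OC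
F6 | step 4 | 5-{3-[2,6-dimethoxy-4-(5-oxopentyl)phenoxy]-5-methoxyphenyl}pentanal | COc1cc(CCCCC=O)cc(c1)Oc1c(OC)cc(CCCCC=O)cc1OC
F7 | step 3 | (3-bromo-5-methoxyphenyl)(2,4,6-trimethoxyphenyl)iodonium 4-methylbenzenesulfonate | COc1cc(Br)cc(c1)[I+]c1c(OC)cc(OC)cc1OC.Cc1ccc(cc1)S(=O)(=O)[O-]
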